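**Retrosynthetic overview**
1. Chalcone C=C: Claisen–Schmidt condensation of a 3-substituted 2-hydroxyacetophenone with 4-(methoxymethoxy)benzaldehyde; the two MOM ethers come off last.
2. C2=C3 of the heptenyl chain: cross-metathesis of a 1,1-diarylprop-2-ene with (S)-1-phenylhex-5-en-3-ol (Keck allylation of 3-phenylpropanal sets 5S).
3. Ring A–C1 bond and the (1R) diaryl-allyl centre: a new enantioselective aromatic Claisen rearrangement of a cinnamyl ether tethered to the chelated 2-oxygen, so that C-allylation can only reach C3 (between the two oxygens) and only the aryl-bearing allyl terminus.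
4. Cinnamyl ether: MOM protection of the 4-OH of 2',4'-dihydroxy-6'-methoxyacetophenone, O-allylation of the 2-OH, cross-metathesis with 4-acetoxystyrene.
5. No ring is formed: all four benzene rings are bought in (acetophenone = ring A, benzaldehyde = ring B, styrene = 4-hydroxyphenyl ring, 3-phenylpropanal = phenyl ring).

Assumption: the target is taken exactly as drawn in the SMILES, (1R) at the diaryl-allyl carbon and (5S) at the carbinol; the facial sense of the new catalyst in step 4 rests on the quadrant model stated there, and the (R,R) ligand is used instead if experiment shows the opposite sense.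

Abbreviations: MOM = methoxymethyl; tBu-box = 2,2'-(propane-2,2-diyl)bis(4-tert-butyl-4,5-dihydrooxazole); H2IMes = 1,3-dimesitylimidazolidin-2-ylidene; fod = 6,6,7,7,8,8,8-heptafluoro-2,2-dimethyloctane-3,5-dionate; MS = molecular sieves.

**Route**

Step 1
Reactants: 1 1-(2,4-dihydroxy-6-methoxyphenyl)ethan-1-one
Product: 2 1-[2-hydroxy-6-methoxy-4-(methoxymethoxy)phenyl]ethan-1-one
Conditions: MOMCl (1.1 equiv), K2CO3, acetone, 0 °C to rt
Reagents that add atoms: chloromethyl methyl ether (MOMCl), COCCl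
Why: Williamson-type O-alkylation (MOM protection) is selective for the 4-OH because the 2-OH is held in a strong hydrogen bond to the acetyl carbonyl and is far less nucleophilic.

Step 2
Reactants: 2 1-[2-hydroxy-6-methoxy-4-(methoxymethoxy)phenyl]ethan-1-one
Product: 3 1-[2-(allyloxy)-6-methoxy-4-(methoxymethoxy)phenyl]ethan-1-one
Conditions: allyl bromide, K2CO3, DMF, 60 °C
Reagents that add atoms: allyl bromide, C=CCBr
Why: Williamson ether synthesis under more forcing conditions alkylates the remaining chelated phenol and places the allyl tether on the oxygen that is ortho to C3, the carbon that must later carry the side chain.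

Step 3
Reactants: 3 1-[2-(allyloxy)-6-methoxy-4-(methoxymethoxy)phenyl]ethan-1-one; 4 4-vinylphenyl acetate (4-acetoxystyrene)
Product: 5 4-[(1E)-3-[2-acetyl-3-methoxy-5-(methoxymethoxy)phenoxy]prop-1-en-1-yl]phenyl acetate
Conditions: second-generation Hoveyda–Grubbs catalyst RuCl2(H2IMes)(=CH-C6H4-2-OiPr) (5 mol%), 4 (3 equiv), CH2Cl2, 40 °C
Reagents that add atoms: none
Why: Olefin cross-metathesis of the unhindered allyl ether with excess styrene gives the thermodynamically favoured E-cinnamyl ether with loss of ethylene, and the acetate keeps the styrene ring electron-poor enough to disfavour later ionisation.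

Step 4
Reactants: 5 4-[(1E)-3-[2-acetyl-3-methoxy-5-(methoxymethoxy)phenoxy]prop-1-en-1-yl]phenyl acetate
Product: 7 4-[(1R)-1-[3-acetyl-2-hydroxy-4-methoxy-6-(methoxymethoxy)phenyl]prop-2-en-1-yl]phenyl acetate, via ortho-dienone 6 (not isolated)
Conditions: [Cu((S,S)-tBu-box)](SbF6)2 (10 mol%), 4 Å MS, CH2Cl2, 0 °C to rt
Reagents that add atoms: none
Why: Proposed new method: catalytic enantioselective aromatic Claisen rearrangement of a benzenoid 2-acylaryl cinnamyl ether; the C2-symmetric divalent-copper Lewis acid binds the ether oxygen and the acetyl oxygen as a six-membered chelate, which polarises the O–CH2 bond (charge-accelerated concerted [3,3] shift through a chair with the aryl group of the E-olefin equatorial), holds the allyl unit on the C3 side so that only C3 and only the aryl-bearing allyl terminus can bond, and shields with the tert-butyl group beside the ether oxygen the face leading to the (S) product, so the new C–C bond sets (1R) before dienone 6 enolises to the phenol and releases the catalyst; closest known reaction type: Lewis-acid-catalysed aromatic Claisen rearrangement of allyl aryl ethers (achiral lanthanide catalysts with 1,3-chirality transfer, and chiral copper Lewis acids shown for two-point-binding allyl vinyl ethers and allyl naphthyl ethers but not, to my knowledge, for a simple benzene ring).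

Step 5
Reactants: 8 3-phenylpropanal
Product: 10 (3S)-1-phenylhex-5-en-3-ol, via stannyl ether 9 (not isolated)
Conditions: allyltributylstannane, Ti(OiPr)4 (10 mol%), (R)-BINOL (20 mol%), 4 Å MS, CH2Cl2, −20 °C; aq. NaHCO3
Reagents that add atoms: allyltributylstannane, C=CC[Sn](CCCC)(CCCC)CCCC
Why: Keck asymmetric allylation, in which the (R)-BINOL–titanium Lewis acid directs the allylstannane to the Re face of the aldehyde, gives the (S) carbinol (C5 of the target) after hydrolysis of the stannyl ether.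

Step 6
Reactants: 7 4-[(1R)-1-[3-acetyl-2-hydroxy-4-methoxy-6-(methoxymethoxy)phenyl]prop-2-en-1-yl]phenyl acetate; 10 (3S)-1-phenylhex-5-en-3-ol
Product: 11 4-[(1R,2E,5S)-1-[3-acetyl-2-hydroxy-4-methoxy-6-(methoxymethoxy)phenyl]-5-hydroxy-7-phenylhept-2-en-1-yl]phenyl acetate
Conditions: RuCl2(H2IMes)(=CH-C6H4-2-OiPr) (10 mol%), 10 (3 equiv), 1,4-benzoquinone (10 mol%), CH2Cl2, 40 °C
Reagents that add atoms: none
Why: Olefin cross-metathesis of the allylically branched terminal olefin with excess unhindered homoallylic alcohol forms C2=C3 with E geometry enforced by the bulky diaryl-methine neighbour, touches neither stereocentre, and benzoquinone suppresses ruthenium-hydride olefin migration.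

Step 7
Reactants: 11 4-[(1R,2E,5S)-1-[3-acetyl-2-hydroxy-4-methoxy-6-(methoxymethoxy)phenyl]-5-hydroxy-7-phenylhept-2-en-1-yl]phenyl acetate; 12 4-(methoxymethoxy)benzaldehyde
Product: 15 (2E)-1-[2-hydroxy-3-[(1R,2E,5S)-5-hydroxy-1-(4-hydroxyphenyl)-7-phenylhept-2-en-1-yl]-6-methoxy-4-(methoxymethoxy)phenyl]-3-[4-(methoxymethoxy)phenyl]prop-2-en-1-one, via deacetylated ketone 13 (not isolated), via aldol adduct 14 (not isolated)
Conditions: KOH (50% aq.), EtOH, rt; aq. NH4Cl
Reagents that add atoms: none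
Why: Claisen–Schmidt (aldol) condensation of the methyl ketone with the non-enolisable aldehyde and E1cB dehydration gives the E-chalcone while the aryl acetate is saponified in the same pot, and the diaryl-allyl C–H is far too weakly acidic for KOH to disturb the (1R) centre.

Step 8
Reactants: 15 (2E)-1-[2-hydroxy-3-[(1R,2E,5S)-5-hydroxy-1-(4-hydroxyphenyl)-7-phenylhept-2-en-1-yl]-6-methoxy-4-(methoxymethoxy)phenyl]-3-[4-(methoxymethoxy)phenyl]prop-2-en-1-one
Product: 18 target, via ring-A-deprotected chalcone 16 (not isolated), via ring-B-deprotected chalcone 17 (not isolated)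
Conditions: HCl (3 M in MeOH), THF, 0 °C to rt
Reagents that add atoms: none
Why: Acid-catalysed transacetalisation removes both MOM ethers as dimethoxymethane at room temperature, mild enough to leave the 2'-hydroxychalcone, the E-olefin and both stereocentres intact.

**Compound list**
1 | 1-(2,4-dihydroxy-6-methoxyphenyl)ethan-1-one | CC(=O)c1c(O)cc(O)cc1OC | starting material
2 | 1-[2-hydroxy-6-methoxy-4-(methoxymethoxy)phenyl]ethan-1-one | CC(=O)c1c(O)cc(OCOC)cc1OC | intermediate
3 | 1-[2-(allyloxy)-6-methoxy-4-(methoxymethoxy)phenyl]ethan-1-one | CC(=O)c1c(OCC=C)cc(OCOC)cc1OC | intermediate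
4 | 4-vinylphenyl acetate (4-acetoxystyrene) | CC(=O)Oc1ccc(C=C)cc1 | starting material
5 | 4-[(1E)-3-[2-acetyl-3-methoxy-5-(methoxymethoxy)phenoxy]prop-1-en-1-yl]phenyl acetate | CC(=O)c1c(OC/C=C/c2ccc(OC(C)=O)cc2)cc(OCOC)cc1OC | intermediate
6 | 4-[(1S)-1-[(1S)-3-acetyl-4-methoxy-6-(methoxymethoxy)-2-oxocyclohexa-3,5-dien-1-yl]prop-2-en-1-yl]phenyl acetate (ortho-dienone) | CC(=O)C1=C(OC)C=C(OCOC)[C@H]([C@H](C=C)c2ccc(OC(C)=O)cc2)C1=O | intermediate
7 | 4-[(1R)-1-[3-acetyl-2-hydroxy-4-methoxy-6-(methoxymethoxy)phenyl]prop-2-en-1-yl]phenyl acetate | CC(=O)c1c(O)c([C@H](C=C)c2ccc(OC(C)=O)cc2)c(OCOC)cc1OC | intermediate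
8 | 3-phenylpropanal | O=CCCc1ccccc1 | starting material
9 | tributyl{[(3S)-1-phenylhex-5-en-3-yl]oxy}stannane | C=CC[C@@H](O[Sn](CCCC)(CCCC)CCCC)CCc1ccccc1 | intermediate
10 | (3S)-1-phenylhex-5-en-3-ol | C=CC[C@@H](O)CCc1ccccc1 | intermediate
11 | 4-[(1R,2E,5S)-1-[3-acetyl-2-hydroxy-4-methoxy-6-(methoxymethoxy)phenyl]-5-hydroxy-7-phenylhept-2-en-1-yl]phenyl acetate | CC(=O)c1c(O)c([C@H](/C=C/C[C@@H](O)CCc2ccccc2)c2ccc(OC(C)=O)cc2)c(OCOC)cc1OC | intermediate
12 | 4-(methoxymethoxy)benzaldehyde | COCOc1ccc(C=O)cc1 | starting material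
13 | 1-[2-hydroxy-3-[(1R,2E,5S)-5-hydroxy-1-(4-hydroxyphenyl)-7-phenylhept-2-en-1-yl]-6-methoxy-4-(methoxymethoxy)phenyl]ethan-1-one | CC(=O)c1c(O)c([C@H](/C=C/C[C@@H](O)CCc2ccccc2)c2ccc(O)cc2)c(OCOC)cc1OC | intermediate
14 | 3-hydroxy-1-[2-hydroxy-3-[(1R,2E,5S)-5-hydroxy-1-(4-hydroxyphenyl)-7-phenylhept-2-en-1-yl]-6-methoxy-4-(methoxymethoxy)phenyl]-3-[4-(methoxymethoxy)phenyl]propan-1-one (both epimers at the new carbinol) | COCOc1ccc(C(O)CC(=O)c2c(O)c([C@H](/C=C/C[C@@H](O)CCc3ccccc3)c3ccc(O)cc3)c(OCOC)cc2OC)cc1 | intermediate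
15 | (2E)-1-[2-hydroxy-3-[(1R,2E,5S)-5-hydroxy-1-(4-hydroxyphenyl)-7-phenylhept-2-en-1-yl]-6-methoxy-4-(methoxymethoxy)phenyl]-3-[4-(methoxymethoxy)phenyl]prop-2-en-1-one | COCOc1ccc(/C=C/C(=O)c2c(O)c([C@H](/C=C/C[C@@H](O)CCc3ccccc3)c3ccc(O)cc3)c(OCOC)cc2OC)cc1 | intermediate
16 | (2E)-1-[2,4-dihydroxy-3-[(1R,2E,5S)-5-hydroxy-1-(4-hydroxyphenyl)-7-phenylhept-2-en-1-yl]-6-methoxyphenyl]-3-[4-(methoxymethoxy)phenyl]prop-2-en-1-one | COCOc1ccc(/C=C/C(=O)c2c(O)c([C@H](/C=C/C[C@@H](O)CCc3ccccc3)c3ccc(O)cc3)c(O)cc2OC)cc1 | intermediate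
17 | (2E)-1-[2-hydroxy-3-[(1R,2E,5S)-5-hydroxy-1-(4-hydroxyphenyl)-7-phenylhept-2-en-1-yl]-6-methoxy-4-(methoxymethoxy)phenyl]-3-(4-hydroxyphenyl)prop-2-en-1-one | Oc1ccc(/C=C/C(=O)c2c(O)c([C@H](/C=C/C[C@@H](O)CCc3ccccc3)c3ccc(O)cc3)c(OCOC)cc2OC)cc1 | intermediate
18 | (2E)-1-[2,4-dihydroxy-3-[(1R,2E,5S)-5-hydroxy-1-(4-hydroxyphenyl)-7-phenylhept-2-en-1-yl]-6-methoxyphenyl]-3-(4-hydroxyphenyl)prop-2-en-1-one | COc1cc(O)c([C@H](/C=C/C[C@@H](O)CCc2ccccc2)c2ccc(O)cc2)c(O)c1C(=O)/C=C/c1ccc(O)cc1 | target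

**Step count and risks**

Total step count: 8. Longest linear sequence: 7 steps (1 → 2 → 3 → 5 → 7 → 11 → 15 → 18); step 5 is a one-step side branch.

The three steps most likely to fail:

Step 4 (the proposed new Claisen rearrangement). It can fail in four ways. The Lewis-acid-bound ether may ionise to a cinnamyl cation and a phenoxide, giving the linear [1,3] product or para products. The catalyst may bind unproductively between the acetyl and the 6-methoxy oxygens. The enantioselectivity may be low or of the opposite sense. The Lewis acid may remove the MOM group or cyclise the product phenol onto the olefin. The fallback is known chemistry, sets out from 2 and 4, comes back at 11, and sets the centre by 1,3-chirality transfer instead of catalyst control. Cross-metathesis of 4 with commercial (R)-but-3-en-2-ol (RuCl2(H2IMes)(=CH-C6H4-2-OiPr), CH2Cl2, 40 °C) gives the allylic alcohol 4-[(1E,3R)-3-hydroxybut-1-en-1-yl]phenyl acetate F1. ClCO2Me and pyridine convert it into the carbonate 4-[(1E,3R)-3-[(methoxycarbonyl)oxy]but-1-en-1-yl]phenyl acetate F2. Pd(PPh3)4 (2 mol%, THF, rt) couples F2 with phenol 2 with net retention (ionisation and phenoxide attack each invert) at the methyl-bearing allyl terminus, which keeps the styrene conjugated, to give the aryl ether 4-[(1E,3R)-3-[2-acetyl-3-methoxy-5-(methoxymethoxy)phenoxy]but-1-en-1-yl]phenyl acetate F3. Eu(fod)3 (10 mol%, CHCl3, 50 °C) then promotes the aromatic Claisen rearrangement through a chair with the methyl group equatorial; the C–O stereocentre is transferred suprafacially to the new C–C bond by way of the ortho-dienone 4-[(1S,2E)-1-[(1S)-3-acetyl-4-methoxy-6-(methoxymethoxy)-2-oxocyclohexa-3,5-dien-1-yl]but-2-en-1-yl]phenyl acetate F4, which enolises to the phenol 4-[(1R,2E)-1-[3-acetyl-2-hydroxy-4-methoxy-6-(methoxymethoxy)phenyl]but-2-en-1-yl]phenyl acetate F5. Cross-metathesis of F5 with 10 under the conditions of step 6 (propene is lost in place of ethylene) gives 11. Because the configuration of this material follows from the chirality transfer, it also serves to check the sense of induction of step 4.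

Step 6 (cross-metathesis at the hindered diaryl-methine olefin). It can fail through low conversion at the congested olefin or through migration of the double bond into conjugation with the two aryl rings. The fallback sets out from 10 and 2 and comes back at 11; it makes the C2=C3 bond in the sigmatropic step, so no metathesis is needed at the hindered carbon. Alcohol 10 is silylated (TBSCl, imidazole, DMF) to tert-butyldimethyl{[(3S)-1-phenylhex-5-en-3-yl]oxy}silane F6 and ozonised (O3, CH2Cl2, −78 °C; PPh3) to the aldehyde (3S)-3-[(tert-butyldimethylsilyl)oxy]-5-phenylpentanal F7. The alkenylzinc reagent generated from 4-ethynylphenyl acetate (Cp2Zr(H)Cl, then Me2Zn) adds to F7 under control of a chiral amino-alcohol ligand (3-exo-morpholinoisoborneol, enantiomer chosen for the 3R product; the 3S epimer is a separable diastereomer) to give the allylic alcohol 4-[(1E,3R,5S)-5-[(tert-butyldimethylsilyl)oxy]-3-hydroxy-7-phenylhept-1-en-1-yl]phenyl acetate F8. ClCO2Me and pyridine give the carbonate 4-[(1E,3R,5S)-5-[(tert-butyldimethylsilyl)oxy]-3-[(methoxycarbonyl)oxy]-7-phenylhept-1-en-1-yl]phenyl acetate F9. Pd(PPh3)4-catalysed etherification of 2 with F9 (net retention, attack at the alkyl-bearing terminus) gives the aryl ether 4-[(1E,3R,5S)-3-[2-acetyl-3-methoxy-5-(methoxymethoxy)phenoxy]-5-[(tert-butyldimethylsilyl)oxy]-7-phenylhept-1-en-1-yl]phenyl acetate F10. Eu(fod)3 (10 mol%, CHCl3, 50 °C) induces the chair Claisen rearrangement (side chain equatorial, hence 2E; 3R is transferred to 1R) through the ortho-dienone 4-[(1S,2E,5S)-1-[(1S)-3-acetyl-4-methoxy-6-(methoxymethoxy)-2-oxocyclohexa-3,5-dien-1-yl]-5-[(tert-butyldimethylsilyl)oxy]-7-phenylhept-2-en-1-yl]phenyl acetate F11 to the phenol 4-[(1R,2E,5S)-1-[3-acetyl-2-hydroxy-4-methoxy-6-(methoxymethoxy)phenyl]-5-[(tert-butyldimethylsilyl)oxy]-7-phenylhept-2-en-1-yl]phenyl acetate F12. HF·pyridine (THF, 0 °C) removes the silyl group and gives 11.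

Step 8 (acidic removal of two MOM groups on the finished chalcone). It can fail because acid cyclises 2'-hydroxychalcones to flavanones, can add methanol to the enone, and could ionise the electron-rich diaryl-allyl centre. The fallback sets out from 11 and comes back at 18; it moves the acid step in front of chalcone formation and runs the condensation without protecting groups. HCl in MeOH (rt) removes the MOM ether of 11 and transesterifies its acetate, giving the triol ketone 1-[2,4-dihydroxy-3-[(1R,2E,5S)-5-hydroxy-1-(4-hydroxyphenyl)-7-phenylhept-2-en-1-yl]-6-methoxyphenyl]ethan-1-one F13. Claisen–Schmidt condensation of F13 with unprotected 4-hydroxybenzaldehyde (excess 60% aq. KOH, EtOH, rt, 3 d; slower because both partners are phenoxides) passes through the aldol adduct 1-[2,4-dihydroxy-3-[(1R,2E,5S)-5-hydroxy-1-(4-hydroxyphenyl)-7-phenylhept-2-en-1-yl]-6-methoxyphenyl]-3-hydroxy-3-(4-hydroxyphenyl)propan-1-one F14 and, after neutralisation with aq. NH4Cl, gives 18 directly.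

**Further compounds**
F1 | step 4 | 4-[(1E,3R)-3-hydroxybut-1-en-1-yl]phenyl acetate | C[C@@H](O)/C=C/c1ccc(OC(C)=O)cc1
F2 | step 4 | 4-[(1E,3R)-3-[(methoxycarbonyl)oxy]but-1-en-1-yl]phenyl acetate | C[C@@H](OC(=O)OC)/C=C/c1ccc(OC(C)=O)cc1
F3 | step 4 | 4-[(1E,3R)-3-[2-acetyl-3-methoxy-5-(methoxymethoxy)phenoxy]but-1-en-1-yl]phenyl acetate | CC(=O)c1c(O[C@H](C)/C=C/c2ccc(OC(C)=O)cc2)cc(OCOC)cc1OC
F4 | step 4 | 4-[(1S,2E)-1-[(1S)-3-acetyl-4-methoxy-6-(methoxymethoxy)-2-oxocyclohexa-3,5-dien-1-yl]but-2-en-1-yl]phenyl acetate | CC(=O)C1=C(OC)C=C(OCOC)[C@H]([C@H](/C=C/C)c2ccc(OC(C)=O)cc2)C1=O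
F5 | step 4 | 4-[(1R,2E)-1-[3-acetyl-2-hydroxy-4-methoxy-6-(methoxymethoxy)phenyl]but-2-en-1-yl]phenyl acetate | CC(=O)c1c(O)c([C@H](/C=C/C)c2ccc(OC(C)=O)cc2)c(OCOC)cc1OC
F6 | step 6 | tert-butyldimethyl{[(3S)-1-phenylhex-5-en-3-yl]oxy}silane | C=CC[C@@H](O[Si](C)(C)C(C)(C)C)CCc1ccccc1
F7 | step 6 | (3S)-3-[(tert-butyldimethylsilyl)oxy]-5-phenylpentanal | O=CC[C@@H](O[Si](C)(C)C(C)(C)C)CCc1ccccc1
F8 | step 6 | 4-[(1E,3R,5S)-5-[(tert-butyldimethylsilyl)oxy]-3-hydroxy-7-phenylhept-1-en-1-yl]phenyl acetate | CC(=O)Oc1ccc(/C=C/[C@H](O)C[C@@H](O[Si](C)(C)C(C)(C)C)CCc2ccccc2)cc1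
F9 | step 6 | 4-[(1E,3R,5S)-5-[(tert-butyldimethylsilyl)oxy]-3-[(methoxycarbonyl)oxy]-7-phenylhept-1-en-1-yl]phenyl acetate | CC(=O)Oc1ccc(/C=C/[C@H](OC(=O)OC)C[C@@H](O[Si](C)(C)C(C)(C)C)CCc2ccccc2)cc1
F10 | step 6 | 4-[(1E,3R,5S)-3-[2-acetyl-3-methoxy-5-(methoxymethoxy)phenoxy]-5-[(tert-butyldimethylsilyl)oxy]-7-phenylhept-1-en-1-yl]phenyl acetate | CC(=O)c1c(O[C@@H](/C=C/c2ccc(OC(C)=O)cc2)C[C@@H](O[Si](C)(C)C(C)(C)C)CCc2ccccc2)cc(OCOC)cc1OC
F11 | step 6 | 4-[(1S,2E,5S)-1-[(1S)-3-acetyl-4-methoxy-6-(methoxymethoxy)-2-oxocyclohexa-3,5-dien-1-yl]-5-[(tert-butyldimethylsilyl)oxy]-7-phenylhept-2-en-1-yl]phenyl acetate | CC(=O)C1=C(OC)C=C(OCOC)[C@H]([C@H](/C=C/C[C@@H](O[Si](C)(C)C(C)(C)C)CCc2ccccc2)c2ccc(OC(C)=O)cc2)C1=O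
F12 | step 6 | 4-[(1R,2E,5S)-1-[3-acetyl-2-hydroxy-4-methoxy-6-(methoxymethoxy)phenyl]-5-[(tert-butyldimethylsilyl)oxy]-7-phenylhept-2-en-1-yl]phenyl acetate | CC(=O)c1c(O)c([C@H](/C=C/C[C@@H](O[Si](C)(C)C(C)(C)C)CCc2ccccc2)c2ccc(OC(C)=O)cc2)c(OCOC)cc1OC
F13 | step 8 | 1-[2,4-dihydroxy-3-[(1R,2E,5S)-5-hydroxy-1-(4-hydroxyphenyl)-7-phenylhept-2-en-1-yl]-6-methoxyphenyl]ethan-1-one | CC(=O)c1c(O)c([C@H](/C=C/C[C@@H](O)CCc2ccccc2)c2ccc(O)cc2)c(O)cc1OC
F14 | step 8 | 1-[2,4-dihydroxy-3-[(1R,2E,5S)-5-hydroxy-1-(4-hydroxyphenyl)-7-phenylhept-2-en-1-yl]-6-methoxyphenyl]-3-hydroxy-3-(4-hydroxyphenyl)propan-1-one (both epimers at the new carbinol) | Oc1ccc(C(O)CC(=O)c2c(O)c([C@H](/C=C/C[C@@H](O)CCc3ccccc3)c3ccc(O)cc3)c(O)cc2OC)cc1
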